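**Retrosynthetic overview**

1. Target 31 comes from 30 by one acid step (C1 methyl enol ether to the C1/C3 diketone, side-chain silyl ether off); 30 from Yamaguchi acylation of the (8S)-carbinol 25, itself from CBS reduction of a C8 ketone; the C13 acetate is installed only after the palladium step.
2. Key disconnection C9–C10: the ten-membered carbocycle (C1–C10) is made from the twelve-membered β-keto macrolactone 19 (ring segment C10–O–C(=O)–C9) by palladium-catalysed decarboxylative ring contraction; the ester carbon leaves as CO2.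
3. Enabling feature: C9–C10 is the central bond of the 1,4-dioxygenated unit C8(O)–C9–C10–C1(=O) of the ten-membered ring. At the C8-ketone level C9 is the only enolisable α-carbon (C7 is an sp2 carbon of the butenolide ring), and with the C1/C3 diketone held as its C1 methyl enol ether C10 is an allyl terminus, so one C10–O ester serves as tether, leaving group and enolate source.
4. 19 comes from acylketene macrolactonisation (C8 acyl Meldrum's acid onto C10–OH); the butenolide from hydroxyl-directed vinylmagnesiation/CO2 of the C6 propargylic alcohol; the epoxide from Shi epoxidation; C6 (and a temporary C3 carbinol) from ProPhenol alkynylations of a C5 enal; C10 from (R)-but-3-yn-2-ol.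
5. Ring order: butenolide, epoxide, twelve-membered lactone, ten-membered carbocycle.

Key step: step 14

Assumption: locants C1–C15 are the germacrane locants of the target (C12 lactone carbonyl, C13 CH2OAc, C14/C15 methyls on C10/C4); (S,S)-ProPhenol is taken to give the (R)-propargylic carbinols drawn (otherwise its antipode is used; C3 is erased in step 12), and C–C bond formation in step 14 is taken to proceed with net retention at C10 (anti ionisation, anti attack), otherwise the route starts from (S)-but-3-yn-2-ol. CIP descriptors at C3, C4 and C6 change along the route with substituent priorities although the geometry does not.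

**Route**

Step 1
Reactants: 1 (R)-but-3-yn-2-ol
Product: 2 (R)-tert-butyl(but-3-yn-2-yloxy)dimethylsilane
Conditions: TBSCl, imidazole, CH2Cl2, 0 °C to rt
Reagents that add atoms: tert-butyldimethylsilyl chloride, CC(C)(C)[Si](C)(C)Cl
Why: Routine silyl ether formation on the secondary alcohol; the C10 stereocentre is taken unchanged from the chiral pool.

Step 2
Reactants: 2 (R)-tert-butyl(but-3-yn-2-yloxy)dimethylsilane; 3 (E)-4,4-dimethoxy-2-methylbut-2-enal
Product: 4 (2E,4R,7R)-7-(tert-butyldimethylsilyloxy)-1,1-dimethoxy-3-methyloct-2-en-5-yn-4-ol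
Conditions: (S,S)-ProPhenol (10 mol%), Me2Zn, Ph3P=O (20 mol%), toluene, 0 °C to rt
Reagents that add atoms: none
Why: Zinc–ProPhenol-catalysed enantioselective alkynylation (1,2-addition of an alkynylzinc to an enal) should give a single C3 carbinol by ligand control; this centre only keeps the intermediates homogeneous and is erased in step 12.

Step 3
Reactants: 4 (2E,4R,7R)-7-(tert-butyldimethylsilyloxy)-1,1-dimethoxy-3-methyloct-2-en-5-yn-4-ol
Product: 5 (2E,4R,7R)-4,7-bis(tert-butyldimethylsilyloxy)-1,1-dimethoxy-3-methyloct-2-en-5-yne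
Conditions: TBSCl, imidazole, DMF, rt
Reagents that add atoms: tert-butyldimethylsilyl chloride, CC(C)(C)[Si](C)(C)Cl
Why: Silylation of the C3 alcohol leaves no free propargylic alkoxide on the C1≡C2 alkyne, so that alkyne stays inert in the directed carbomagnesiation of step 6.

Step 4
Reactants: 5 (2E,4R,7R)-4,7-bis(tert-butyldimethylsilyloxy)-1,1-dimethoxy-3-methyloct-2-en-5-yne
Product: 6 (2E,4R,7R)-4,7-bis(tert-butyldimethylsilyloxy)-3-methyloct-2-en-5-ynal
Conditions: oxalic acid (10% aq.), THF, rt
Reagents that add atoms: water, O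
Why: Acid-catalysed acetal hydrolysis; the dimethyl acetal of an enal is far more labile than secondary TBS ethers, and the (E)-trisubstituted olefin is configurationally stable.

Step 5
Reactants: 6 (2E,4R,7R)-4,7-bis(tert-butyldimethylsilyloxy)-3-methyloct-2-en-5-ynal; 7 tert-butyldiphenyl(prop-2-yn-1-yloxy)silane
Product: 8 (4R,5E,7R,10R)-7,10-bis(tert-butyldimethylsilyloxy)-1-(tert-butyldiphenylsilyloxy)-6-methylundec-5-ene-2,8-diyn-4-ol
Conditions: (S,S)-ProPhenol (10 mol%), Me2Zn, Ph3P=O (20 mol%), toluene, 0 °C to rt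
Reagents that add atoms: none
Why: A second zinc–ProPhenol alkynylation of the enal sets the C6 carbinol by ligand control (R here, 6S in the target once the epoxide changes the CIP priorities) and brings in C7, C11 and C13.

Step 6
Reactants: 8 (4R,5E,7R,10R)-7,10-bis(tert-butyldimethylsilyloxy)-1-(tert-butyldiphenylsilyloxy)-6-methylundec-5-ene-2,8-diyn-4-ol
Product: 10 (5R)-5-[(1E,3R,6R)-3,6-bis(tert-butyldimethylsilyloxy)-2-methylhept-1-en-4-yn-1-yl]-3-[(tert-butyldiphenylsilyloxy)methyl]-4-vinylfuran-2(5H)-one, via alkenylmagnesium chelate 9 (not isolated)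
Conditions: CH2=CHMgCl (5 equiv), THF/toluene, 65 °C; then CO2, −20 °C to rt; then 1 M HCl
Reagents that add atoms: vinylmagnesium chloride, C=C[Mg]Cl; carbon dioxide, O=C=O
Why: Hydroxyl-directed anti-carbomagnesiation of the propargylic alkoxide puts vinyl on the proximal alkyne carbon C7 and magnesium on C11 in a five-membered chelate, and carboxylation followed by acid-promoted lactonisation of the (Z)-γ-hydroxy acid closes the butenolide; the bis-silylated C1≡C2 alkyne has no free alkoxide and should not react, and 2-(silyloxymethyl)alkenyl Grignard reagents are known to resist β-elimination.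

Step 7
Reactants: 10 vinyl butenolide from step 6
Product: 11 (5S)-5-{(2R,3S)-3-[(1S,4R)-1,4-bis(tert-butyldimethylsilyloxy)pent-2-yn-1-yl]-3-methyloxiran-2-yl}-3-[(tert-butyldiphenylsilyloxy)methyl]-4-vinylfuran-2(5H)-one
Conditions: D-fructose-derived Shi ketone (30 mol%), KHSO5 (Oxone), K2CO3, Bu4NHSO4, MeCN/dimethoxymethane/aq. buffer (pH 10.5), 0 °C
Reagents that add atoms: potassium peroxymonosulfate, [K+].[O-]S(=O)(=O)OO
Why: Shi asymmetric epoxidation: the chiral dioxirane transfers oxygen through a spiro transition state to the only electron-rich olefin, the (E)-trisubstituted C4=C5, and should set (4S,5R) by reagent control in the same sense that gives (R,R)-epoxides from trans-stilbene-type olefins, while the electron-poor vinyl butenolide and the alkyne are left alone.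

Step 8
Reactants: 11 epoxy vinyl butenolide from step 7
Product: 13 C8 carboxylic acid (the 4-carboxybutenolide corresponding to 11; 3S,4S,5R,6S,10R), via C8 aldehyde 12 (not isolated)
Conditions: O3, CH2Cl2, −78 °C; Me2S; then NaClO2, NaH2PO4, 2-methyl-2-butene, t-BuOH/H2O, 0 °C
Reagents that add atoms: ozone, [O-][O+]=O; sodium chlorite, [Na+].[O-]Cl=O
Why: Ozonolysis cleaves the terminal vinyl group (more reactive than the electron-poor tetrasubstituted butenolide olefin and the alkyne) and Pinnick oxidation takes the resulting aldehyde to the acid; no stereocentre is touched.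

Step 9
Reactants: 13 C8 carboxylic acid
Product: 14 C8 acyl Meldrum's acid (enol form; C3 and C10 TBS ethers, C13 TBDPS ether)
Conditions: Meldrum's acid, EDC·HCl, DMAP, CH2Cl2, 0 °C to rt
Reagents that add atoms: Meldrum's acid (2,2-dimethyl-1,3-dioxane-4,6-dione), CC1(C)OC(=O)CC(=O)O1
Why: Carbodiimide-mediated C-acylation of Meldrum's acid is the standard entry to acyl Meldrum's acids and installs C9 as a latent acylketene; no ynone is present yet, so no Michael acceptor competes for the Meldrum's acid anion.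

Step 10
Reactants: 14 C8 acyl Meldrum's acid
Product: 15 diol acyl Meldrum's acid (C3–OH and C10–OH free; 3S,4R,5R,6S,10R)
Conditions: HF·pyridine, pyridine, THF, 0 °C to rt
Reagents that add atoms: none
Why: Buffered HF·pyridine should cleave the two secondary TBS ethers while the more robust primary TBDPS ether, the epoxide and the acyl Meldrum's acid survive (selective desilylation).

Step 11
Reactants: 15 diol acyl Meldrum's acid
Product: 17 twelve-membered β-keto lactone (ring C10–O–C(=O)–C9H2–C8(=O)–C7; C1≡C2 alkyne; C3 carbinol), via acylketene 16 (not isolated)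
Conditions: toluene (0.001 M, slow addition), 100 °C
Reagents that add atoms: none
Why: Thermal fragmentation of the acyl Meldrum's acid gives an acylketene that is trapped by the C10 hydroxyl (acylketene macrolactonisation) at high dilution; the nine-membered alternative through the hindered C3 hydroxyl should be disfavoured.

Step 12
Reactants: 17 twelve-membered β-keto lactone
Product: 18 macrocyclic epoxy ynone (C3 ketone conjugated to C1≡C2; 4S,5R,6S,10R)
Conditions: Dess–Martin periodinane, NaHCO3, CH2Cl2, 0 °C to rt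
Reagents that add atoms: none
Why: Dess–Martin oxidation of the remaining propargylic α-epoxy alcohol gives the ynone under neutral conditions that leave the β-keto lactone and epoxide alone, and it removes the temporary C3 stereocentre.

Step 13
Reactants: 18 macrocyclic epoxy ynone
Product: 19 macrocyclic (E)-C1 methyl enol ether (C3(=O)–C2H=C1(OMe)–C10 with C10 and C3 cis; 4S,5R,6S,10R)
Conditions: MeOH, PMe3 (10 mol%), CH2Cl2, −20 to 0 °C
Reagents that add atoms: methanol, CO
Why: Phosphine-catalysed oxa-Michael addition of methanol to the ynone should give the thermodynamic (E)-β-methoxy enone, which masks the C1/C3 diketone and makes C10 an allyl terminus; C-attack of the β-keto lactone enolate on C1 would require an s-cis ester inside the macrocycle and should be slow.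

Step 14
Reactants: 19 macrocyclic (E)-C1 methyl enol ether
Product: 22 ten-membered carbocycle with C8 ketone and C1 methyl enol ether and C13 TBDPS ether (4S 5R 6S 10S), via allylpalladium carboxylate ion pair 20 (not isolated), via allylpalladium enolate 21 (not isolated)
Conditions: Pd2(dba)3 (5 mol%), PPh3 (25 mol%), THF (0.002 M), 25 to 40 °C
Reagents that add atoms: none
Why: Proposed new method: zerovalent palladium should ionise the C10–O bond of 19 anti to the ester, giving a 2-methoxy-π-allylpalladium cation (C10–C1–C2, conjugated to the C3 ketone) paired with the C8 β-keto carboxylate (20); loss of CO2 gives palladium enolate 21, regiodefined because the C8 ketone has α-hydrogens only at C9, and C-allylation at C10 forms the C9–C10 bond. The closest known reaction types are the Tsuji–Saegusa decarboxylative allylation of allyl β-keto esters and Tsuji–Trost macrocyclisations; new here are its use as a 12-to-10 ring contraction of a macrolide and the 2-alkoxy, 3-acyl substituted allyl unit. The ten-membered carbocycle is closed by attack of the enolate carbon on the proximal allyl terminus, so the allyl unit ends up inside the ring, and the two ends are held together as an ion pair whose entropic cost was paid in the easier twelve-membered lactonisation. The new C10 stereocentre should be set by the C10–O stereocentre through double inversion, (10R)-ester to (10S)-product. The step needs C- over O-allylation and attack at C10 rather than C2: only attack at C10 keeps the C1=C2 enol ether conjugated to the C3 ketone, C2 is shielded by the acyl group, and no second allylic ester is present because C13 stays a silyl ether until step 16. The only tether atom, the ester carbon, is lost as CO2, so nothing has to be removed afterwards.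

Step 15
Reactants: 22 ten-membered carbocycle (C13 TBDPS ether)
Product: 23 C13 primary alcohol (C8 ketone, C1 methyl enol ether; 4S,5R,6S,10S)
Conditions: TBAF, AcOH, THF, 0 °C to rt
Reagents that add atoms: none
Why: Acetic acid-buffered fluoride cleaves the primary TBDPS ether; buffering protects the base-sensitive ene-dione, the epoxide and the enol ether.

Step 16
Reactants: 23 C13 primary alcohol
Product: 24 C13 acetate (C8 ketone, C1 methyl enol ether; 4S,5R,6S,10S)
Conditions: Ac2O, pyridine, DMAP (cat.), CH2Cl2, 0 °C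
Reagents that add atoms: acetic anhydride, CC(=O)OC(C)=O
Why: Acetylation of the only free hydroxyl; the allylic acetate is introduced after the palladium step because it would itself ionise there.

Step 17
Reactants: 24 C13 acetate
Product: 25 (8S)-carbinol (C13 acetate, C1 methyl enol ether; 4S,5R,6S,8S,10S)
Conditions: (R)-2-methyl-CBS-oxazaborolidine (20 mol%), catecholborane, toluene/CH2Cl2, −78 to −40 °C; pH 7 buffer work-up
Reagents that add atoms: none
Why: Corey–Bakshi–Shibata reduction: C8 is the only electrophilic ketone (C3 is a deactivated vinylogous ester carbonyl), and with the fully substituted butenolide carbon C7 as the large group the (R)-oxazaborolidine should deliver hydride to give the (8S)-alcohol by reagent control.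

Step 18
Reactants: 26 4-methylfuran-2(5H)-one
Product: 29 (Z)-3-methyl-4-(triethylsilyloxy)but-2-enoic acid, via sodium hydroxy carboxylate 27 (not isolated), via bis-silyl derivative 28 (not isolated)
Conditions: NaOH, H2O/MeOH, rt, evaporate; TESCl, imidazole, DMF, 0 °C; K2CO3 (cat.), MeOH/H2O, 0 °C, then pH 5 buffer
Reagents that add atoms: sodium hydroxide, [Na+].[OH-]; chlorotriethylsilane, CC[Si](Cl)(CC)CC
Why: Saponification of the butenolide fixes the (Z)-geometry (carboxylate and CH2OH were cis in the ring), and bis-silylation followed by selective hydrolysis of the labile silyl ester gives the O-protected acid, which cannot relactonise.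

Step 19
Reactants: 25 (8S)-carbinol; 29 (Z)-3-methyl-4-(triethylsilyloxy)but-2-enoic acid
Product: 30 C8 ester (side-chain TES ether, C13 acetate, C1 methyl enol ether; 4S,5R,6S,8S,10S)
Conditions: 29, 2,4,6-trichlorobenzoyl chloride, Et3N, THF, 0 °C; then 25, DMAP, toluene, 0 °C to rt
Reagents that add atoms: none
Why: Yamaguchi esterification (mixed anhydride, DMAP acyl transfer) should acylate the hindered allylic C8 alcohol with retention at C8; low temperature limits Z/E isomerisation of the enoate.

Step 20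
Reactants: 30 C8 ester
Product: 31 CNP0295642.1 (target; 4S,5R,6S,8S,10S)
Conditions: 1 M aq. HCl, THF, 0 °C to rt
Reagents that add atoms: water, O
Why: Dilute aqueous acid hydrolyses the vinylogous methyl ester to the C1/C3 β-diketone and cleaves the triethylsilyl ether in one operation, under conditions the α-keto epoxide, the acetate and the (Z)-hydroxy enoate should tolerate.

**Compound list**

1 | (R)-but-3-yn-2-ol | C[C@@H](O)C#C | starting material
2 | (R)-tert-butyl(but-3-yn-2-yloxy)dimethylsilane | C[C@@H](O[Si](C)(C)C(C)(C)C)C#C | intermediate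
3 | (E)-4,4-dimethoxy-2-methylbut-2-enal | O=C/C(C)=C/C(OC)OC | starting material
4 | (2E,4R,7R)-7-(tert-butyldimethylsilyloxy)-1,1-dimethoxy-3-methyloct-2-en-5-yn-4-ol | C[C@@H](O[Si](C)(C)C(C)(C)C)C#C[C@H](O)/C(C)=C/C(OC)OC | intermediate
5 | (2E,4R,7R)-4,7-bis(tert-butyldimethylsilyloxy)-1,1-dimethoxy-3-methyloct-2-en-5-yne | C[C@@H](O[Si](C)(C)C(C)(C)C)C#C[C@H](O[Si](C)(C)C(C)(C)C)/C(C)=C/C(OC)OC | intermediate
6 | (2E,4R,7R)-4,7-bis(tert-butyldimethylsilyloxy)-3-methyloct-2-en-5-ynal | C[C@@H](O[Si](C)(C)C(C)(C)C)C#C[C@H](O[Si](C)(C)C(C)(C)C)/C(C)=C/C=O | intermediate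
7 | tert-butyldiphenyl(prop-2-yn-1-yloxy)silane | C#CCO[Si](c1ccccc1)(c1ccccc1)C(C)(C)C | starting material
8 | (4R,5E,7R,10R)-7,10-bis(tert-butyldimethylsilyloxy)-1-(tert-butyldiphenylsilyloxy)-6-methylundec-5-ene-2,8-diyn-4-ol | C[C@@H](O[Si](C)(C)C(C)(C)C)C#C[C@H](O[Si](C)(C)C(C)(C)C)/C(C)=C/[C@@H](O)C#CCO[Si](c1ccccc1)(c1ccccc1)C(C)(C)C | intermediate
9 | alkenylmagnesium chelate (five-membered C6–O–Mg–C11 ring, vinyl on C7) | C[C@@H](O[Si](C)(C)C(C)(C)C)C#C[C@H](O[Si](C)(C)C(C)(C)C)/C(C)=C/[C@H]1O[Mg]C(CO[Si](c2ccccc2)(c2ccccc2)C(C)(C)C)=C1C=C | intermediate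
10 | (5R)-5-[(1E,3R,6R)-3,6-bis(tert-butyldimethylsilyloxy)-2-methylhept-1-en-4-yn-1-yl]-3-[(tert-butyldiphenylsilyloxy)methyl]-4-vinylfuran-2(5H)-one | C[C@@H](O[Si](C)(C)C(C)(C)C)C#C[C@H](O[Si](C)(C)C(C)(C)C)/C(C)=C/[C@H]1OC(=O)C(CO[Si](c2ccccc2)(c2ccccc2)C(C)(C)C)=C1C=C | intermediate
11 | (5S)-5-{(2R,3S)-3-[(1S,4R)-1,4-bis(tert-butyldimethylsilyloxy)pent-2-yn-1-yl]-3-methyloxiran-2-yl}-3-[(tert-butyldiphenylsilyloxy)methyl]-4-vinylfuran-2(5H)-one | C[C@@H](O[Si](C)(C)C(C)(C)C)C#C[C@H](O[Si](C)(C)C(C)(C)C)[C@@]1(C)O[C@@H]1[C@H]2OC(=O)C(CO[Si](c3ccccc3)(c3ccccc3)C(C)(C)C)=C2C=C | intermediate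
12 | C8 aldehyde (4-formylbutenolide analogue of 11; 3S,4S,5R,6S,10R) | C[C@@H](O[Si](C)(C)C(C)(C)C)C#C[C@H](O[Si](C)(C)C(C)(C)C)[C@@]1(C)O[C@@H]1[C@H]2OC(=O)C(CO[Si](c3ccccc3)(c3ccccc3)C(C)(C)C)=C2C=O | intermediate
13 | C8 carboxylic acid (4-carboxybutenolide analogue of 11; 3S,4S,5R,6S,10R) | C[C@@H](O[Si](C)(C)C(C)(C)C)C#C[C@H](O[Si](C)(C)C(C)(C)C)[C@@]1(C)O[C@@H]1[C@H]2OC(=O)C(CO[Si](c3ccccc3)(c3ccccc3)C(C)(C)C)=C2C(=O)O | intermediate
14 | C8 acyl Meldrum's acid, enol form (C3 and C10 TBS ethers, C13 TBDPS ether; 3S,4S,5R,6S,10R) | C[C@@H](O[Si](C)(C)C(C)(C)C)C#C[C@H](O[Si](C)(C)C(C)(C)C)[C@@]1(C)O[C@@H]1[C@H]2OC(=O)C(CO[Si](c3ccccc3)(c3ccccc3)C(C)(C)C)=C2C(O)=C4C(=O)OC(C)(C)OC4=O | intermediate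
15 | diol acyl Meldrum's acid (C3–OH and C10–OH free; 3S,4R,5R,6S,10R) | C[C@@H](O)C#C[C@H](O)[C@@]1(C)O[C@@H]1[C@H]2OC(=O)C(CO[Si](c3ccccc3)(c3ccccc3)C(C)(C)C)=C2C(O)=C4C(=O)OC(C)(C)OC4=O | intermediate
16 | acylketene (C7–C8(=O)–C9H=C=O; C3–OH and C10–OH free) | C[C@@H](O)C#C[C@H](O)[C@@]1(C)O[C@@H]1[C@H]2OC(=O)C(CO[Si](c3ccccc3)(c3ccccc3)C(C)(C)C)=C2C(=O)C=C=O | intermediate
17 | twelve-membered β-keto lactone (C10–O–C(=O)–C9H2–C8(=O); C1≡C2 alkyne; C3 carbinol; 3S,4R,5R,6S,10R) | C[C@@H]1C#C[C@H](O)[C@@]2(C)O[C@@H]2[C@H]3OC(=O)C(CO[Si](c4ccccc4)(c4ccccc4)C(C)(C)C)=C3C(=O)CC(=O)O1 | intermediate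
18 | macrocyclic epoxy ynone (C3 ketone; 4S,5R,6S,10R) | C[C@@H]1C#CC(=O)[C@@]2(C)O[C@@H]2[C@H]3OC(=O)C(CO[Si](c4ccccc4)(c4ccccc4)C(C)(C)C)=C3C(=O)CC(=O)O1 | intermediate
19 | macrocyclic (E)-C1 methyl enol ether, the twelve-membered allyl β-keto lactone (4S,5R,6S,10R) | C[C@@H]1/C(OC)=C\C(=O)[C@@]2(C)O[C@@H]2[C@H]3OC(=O)C(CO[Si](c4ccccc4)(c4ccccc4)C(C)(C)C)=C3C(=O)CC(=O)O1 | intermediate
20 | ion pair of the (2-methoxyallyl)bis(triphenylphosphine)palladium cation with the C8 β-keto carboxylate (drawn as the C10-bound σ form, palladium anti to the departed oxygen) | C[C@H]([Pd-]([P+](c1ccccc1)(c1ccccc1)c1ccccc1)[P+](c1ccccc1)(c1ccccc1)c1ccccc1)/C(OC)=C\C(=O)[C@@]2(C)O[C@@H]2[C@H]3OC(=O)C(CO[Si](c4ccccc4)(c4ccccc4)C(C)(C)C)=C3C(=O)CC(=O)[O-] | intermediate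
21 | allylpalladium enolate after loss of CO2 (C8 enolate, C9 methylene terminus; drawn as the C10-bound σ form) | C[C@H]([Pd-]([P+](c1ccccc1)(c1ccccc1)c1ccccc1)[P+](c1ccccc1)(c1ccccc1)c1ccccc1)/C(OC)=C\C(=O)[C@@]2(C)O[C@@H]2[C@H]3OC(=O)C(CO[Si](c4ccccc4)(c4ccccc4)C(C)(C)C)=C3C([O-])=C | intermediate
22 | ten-membered carbocycle: C8 ketone, (E)-C1 methyl enol ether, 4,5-epoxide, 7(11)-en-12,6-olide, C13 TBDPS ether (4S,5R,6S,10S) | C[C@@H]1/C(OC)=C\C(=O)[C@@]2(C)O[C@@H]2[C@H]3OC(=O)C(CO[Si](c4ccccc4)(c4ccccc4)C(C)(C)C)=C3C(=O)C1 | intermediate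
23 | C13 primary alcohol of 22 (4S,5R,6S,10S) | C[C@@H]1/C(OC)=C\C(=O)[C@@]2(C)O[C@@H]2[C@H]3OC(=O)C(CO)=C3C(=O)C1 | intermediate
24 | C13 acetate, C8 ketone (4S,5R,6S,10S) | C[C@@H]1/C(OC)=C\C(=O)[C@@]2(C)O[C@@H]2[C@H]3OC(=O)C(COC(C)=O)=C3C(=O)C1 | intermediate
25 | (8S)-carbinol, C13 acetate, C1 methyl enol ether (4S,5R,6S,8S,10S) | C[C@@H]1/C(OC)=C\C(=O)[C@@]2(C)O[C@@H]2[C@H]3OC(=O)C(COC(C)=O)=C3[C@@H](O)C1 | intermediate
26 | 4-methylfuran-2(5H)-one | CC1=CC(=O)OC1 | starting material
27 | sodium (Z)-4-hydroxy-3-methylbut-2-enoate | [Na+].[O-]C(=O)/C=C(/C)CO | intermediate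
28 | triethylsilyl (Z)-3-methyl-4-(triethylsilyloxy)but-2-enoate | CC[Si](CC)(CC)OC(=O)/C=C(/C)CO[Si](CC)(CC)CC | intermediate
29 | (Z)-3-methyl-4-(triethylsilyloxy)but-2-enoic acid | OC(=O)/C=C(/C)CO[Si](CC)(CC)CC | intermediate
30 | C8 (Z)-3-methyl-4-(triethylsilyloxy)but-2-enoate of 25 (4S,5R,6S,8S,10S) | C[C@@H]1/C(OC)=C\C(=O)[C@@]2(C)O[C@@H]2[C@H]3OC(=O)C(COC(C)=O)=C3[C@@H](OC(=O)/C=C(/C)CO[Si](CC)(CC)CC)C1 | intermediate
31 | CNP0295642.1: 13-acetoxy-4,5-epoxy-8-[(Z)-4-hydroxy-3-methylbut-2-enoyloxy]-1,3-dioxogermacr-7(11)-en-12,6-olide (4S,5R,6S,8S,10S) | CC(=O)OCC1=C2[C@@H](OC(=O)/C=C(/C)CO)C[C@H](C)C(=O)CC(=O)[C@@]3(C)O[C@@H]3[C@H]2OC1=O | target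

**Step count and risks**

Total: 20 steps. Longest linear sequence: 19 steps (steps 1–17, 19 and 20, from (R)-but-3-yn-2-ol); step 18 makes the side-chain acid.

Steps most likely to fail:

Step 14 (proposed new method). The palladium enolate may be protonated before it finds C10 (giving the seco methyl ketone and a diene), it may collapse at oxygen or at C2, the open ion pair may oligomerise, or the C10 configuration may erode by π–σ–π isomerisation through the acyl-bearing C2 terminus. The fallback uses known chemistry, a Tsuji–Trost macrocyclisation with a stabilised β-keto ester nucleophile followed by dealkoxycarbonylation; it sets out from 15 and comes back at 23. Compound 15 is heated with excess 2-(trimethylsilyl)ethanol (toluene, 80 °C), so that the acylketene is trapped intermolecularly as the acyclic 2-(trimethylsilyl)ethyl β-keto ester diol F1. The less hindered C10 hydroxyl is converted selectively into the methyl carbonate F2 (ClCO2Me, pyridine, −20 °C), and Dess–Martin oxidation of the C3 carbinol gives the acyclic ynone F3. DABCO-catalysed addition of methanol gives the (E)-methyl enol ether carbonate F4. Pd(PPh3)4 with dppe in THF at high dilution ionises the carbonate, the liberated methoxide deprotonates the β-keto ester, and intramolecular allylic alkylation at C10 (double inversion) closes the ten-membered ring as the C9 ester F5. TBAF then cleaves the 2-(trimethylsilyl)ethyl ester (the β-keto acid decarboxylates) together with the TBDPS ether and gives 23.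

Step 13. The catalytic base may turn the β-keto lactone into an enolate that adds as a carbon nucleophile to the ynone (intra- or intermolecular Michael addition), or methoxide may open the macrolactone. The fallback sets out from 18 and comes back at 19: morpholine (1 equiv, CH2Cl2, −40 °C) adds to the ynone without any base to give the macrocyclic enaminone F6, and camphorsulfonic acid in dry methanol then exchanges the amine for methoxide to give 19.

Step 7. Oxygen transfer to an olefin flanked by two allylic oxygens may be slow and the facial selectivity insufficient. The fallback replaces reagent control by substrate control; it sets out from 8 and comes back at 11. The magnesium chelate of step 6 is quenched with iodine instead of CO2 to give the (Z)-iodo dienol F7. mCPBA epoxidation directed by the free C6 hydroxyl (threo selectivity enforced by A1,3 strain with the cis C4 methyl) gives the threo epoxy alcohol F8. Carbonylative lactonisation (PdCl2(PPh3)2, CO, Et3N, THF, 50 °C) then closes the butenolide and gives 11.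

Further compounds
F1 | step 14 | acyclic 2-(trimethylsilyl)ethyl β-keto ester diol (C3–OH and C10–OH free; 3S,4R,5R,6S,10R) | C[C@@H](O)C#C[C@H](O)[C@@]1(C)O[C@@H]1[C@H]2OC(=O)C(CO[Si](c3ccccc3)(c3ccccc3)C(C)(C)C)=C2C(=O)CC(=O)OCC[Si](C)(C)C
F2 | step 14 | C10 methyl carbonate of F1 (C3–OH free) | C[C@@H](OC(=O)OC)C#C[C@H](O)[C@@]1(C)O[C@@H]1[C@H]2OC(=O)C(CO[Si](c3ccccc3)(c3ccccc3)C(C)(C)C)=C2C(=O)CC(=O)OCC[Si](C)(C)C
F3 | step 14 | acyclic epoxy ynone carbonate (C3 ketone) | C[C@@H](OC(=O)OC)C#CC(=O)[C@@]1(C)O[C@@H]1[C@H]2OC(=O)C(CO[Si](c3ccccc3)(c3ccccc3)C(C)(C)C)=C2C(=O)CC(=O)OCC[Si](C)(C)C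
F4 | step 14 | acyclic (E)-C1 methyl enol ether with C10 allylic methyl carbonate and 2-(trimethylsilyl)ethyl β-keto ester | C[C@@H](OC(=O)OC)/C(OC)=C\C(=O)[C@@]1(C)O[C@@H]1[C@H]2OC(=O)C(CO[Si](c3ccccc3)(c3ccccc3)C(C)(C)C)=C2C(=O)CC(=O)OCC[Si](C)(C)C
F5 | step 14 | ten-membered carbocycle bearing the C9 2-(trimethylsilyl)ethyl ester (C9 epimers; 4S,5R,6S,10S) | C[C@@H]1/C(OC)=C\C(=O)[C@@]2(C)O[C@@H]2[C@H]3OC(=O)C(CO[Si](c4ccccc4)(c4ccccc4)C(C)(C)C)=C3C(=O)C1C(=O)OCC[Si](C)(C)C
F6 | step 13 | macrocyclic (E)-C1 morpholino enaminone | C[C@@H]1/C(N2CCOCC2)=C\C(=O)[C@@]3(C)O[C@@H]3[C@H]4OC(=O)C(CO[Si](c5ccccc5)(c5ccccc5)C(C)(C)C)=C4C(=O)CC(=O)O1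
F7 | step 7 | (Z)-iodo dienol (C7 vinyl, C11 iodide cis to the C6 carbinol; C4=C5 olefin intact) | C[C@@H](O[Si](C)(C)C(C)(C)C)C#C[C@H](O[Si](C)(C)C(C)(C)C)/C(C)=C/[C@@H](O)/C(C=C)=C(\I)CO[Si](c1ccccc1)(c1ccccc1)C(C)(C)C
F8 | step 7 | threo epoxy alcohol of F7 (4S,5R-epoxide, free C6–OH) | C[C@@H](O[Si](C)(C)C(C)(C)C)C#C[C@H](O[Si](C)(C)C(C)(C)C)[C@@]1(C)O[C@@H]1[C@@H](O)/C(C=C)=C(\I)CO[Si](c2ccccc2)(c2ccccc2)C(C)(C)C
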